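**Plan**

- The retrosynthesis cuts, in this order: the C6'=C7' alkene (back to a vinyl group), the two oxirane C–O bonds at C2' and C3' (back to an E alkene), the aryl O–C1' bond, and the C4'–C5' bond. The chain is numbered from OCH2 = C1'.
- Forward: methyl 3-methylbut-2-enoate is joined through its silyl dienolate to acrolein at C4'–C5'. Silylation and ester reduction give a dienol, which is etherified with 7-hydroxy-8-methoxycoumarin. The oxirane, the only ring made, is closed next, and desilylation and cross-metathesis with 2-methylbut-2-ene finish the target.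
- Enabling feature: C2' and C3' of the oxirane derive from an E-trisubstituted C2'=C3' alkene whose C1' oxygen is already the O7 aryl ether of the benzopyranone. No allylic OH is left to direct a metal oxidant, so the oxygen must come from a chiral dioxirane, and the other two C=C bonds (vinyl, pyranone C3=C4) are much poorer nucleophiles.
- Stereochemistry: C5' (R) comes from a catalytic asymmetric vinylogous Mukaiyama aldol on the Re face of acrolein. C2' and C3' (R,R) come from the D-fructose-derived ketone catalyst, and their trans relation from the E alkene.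

Key step: step 6

Remark: the (R,R)-bisphosphoramide is assumed to send the dienolate to the Re face of acrolein as with other conjugated aldehydes; the configuration of the aldol product is to be checked as its Mosher esters, and the (S,S)-ligand is the remedy if the sense proves opposite.
Remark: the geometry of the ketene acetal double bond of the silyl dienolate is not controlled and does not matter, since that bond becomes the ester carbonyl again in step 2.

**Route**

Step 1
Reactants: 1 methyl 3-methylbut-2-enoate
Product: 3 tert-butyl[(1-methoxy-3-methylbuta-1,3-dien-1-yl)oxy]dimethylsilane (silyl dienolate), via lithium dienolate 2 (not isolated)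
Conditions: LiN(i-Pr)2, THF, −78 °C; then TBSCl, DMPU, −78 °C → rt; distillation
Reagents that add atoms: tert-butyldimethylsilyl chloride (TBSCl), CC(C)(C)[Si](C)(C)Cl
Why: Kinetic γ-deprotonation of the β,β-dimethyl enoate by the amide base gives the cross-conjugated lithium dienolate, which the silyl chloride traps on oxygen (silyl ketene acetal formation).

Step 2
Reactants: 3 tert-butyl[(1-methoxy-3-methylbuta-1,3-dien-1-yl)oxy]dimethylsilane; 4 acrolein (freshly distilled)
Product: 6 methyl (2E,5R)-5-hydroxy-3-methylhepta-2,6-dienoate, via trichlorosilyl aldolate 5 (not isolated)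
Conditions: SiCl4 (1.1 equiv), (R,R)-bisphosphoramide N,N'-dimethyl-N,N'-bis[(11bR)-3,5-dimethyl-4-oxido-3,5-dihydro-4H-dinaphtho[2,1-d:1',2'-f][1,3,2]diazaphosphepin-4-yl]pentane-1,5-diamine (2 mol %), CH2Cl2, −78 °C; then cold sat. aq. NaHCO3, filtration through Celite
Reagents that add atoms: none
Why: In this Lewis-base-activated SiCl4 vinylogous Mukaiyama aldol the bisphosphoramide-bound trichlorosilyl cation binds acrolein and the dienolate attacks through its γ-carbon in an open transition state on the Re face of the aldehyde, which sets C5 as R, while the s-trans diene gives the E enoate, 1,2-addition is the normal course for an enal, and the weakly acidic free SiCl4 leaves acrolein unpolymerised.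

Step 3
Reactants: 6 methyl (2E,5R)-5-hydroxy-3-methylhepta-2,6-dienoate
Product: 7 methyl (2E,5R)-5-(tert-butyldimethylsilyloxy)-3-methylhepta-2,6-dienoate
Conditions: TBSCl, imidazole, DMF, rt
Reagents that add atoms: tert-butyldimethylsilyl chloride (TBSCl), CC(C)(C)[Si](C)(C)Cl
Why: Imidazole-promoted silylation of the secondary allylic alcohol (standard silyl ether formation) masks the hydroxyl for the hydride reduction and the Mitsunobu step, where a free secondary allylic alcohol would compete, and does not touch the C5 centre.

Step 4
Reactants: 7 methyl (2E,5R)-5-(tert-butyldimethylsilyloxy)-3-methylhepta-2,6-dienoate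
Product: 8 (2E,5R)-5-(tert-butyldimethylsilyloxy)-3-methylhepta-2,6-dien-1-ol
Conditions: i-Bu2AlH (2.2 equiv), CH2Cl2, −78 °C; aq. KNaC4H4O6 (potassium sodium tartrate) work-up
Reagents that add atoms: none
Why: i-Bu2AlH delivers two hydrides to the ester carbonyl (1,2-reduction of an α,β-unsaturated ester) at low temperature and gives the E allylic alcohol without conjugate reduction, alkene migration or loss of the silyl ether.

Step 5
Reactants: 8 (2E,5R)-5-(tert-butyldimethylsilyloxy)-3-methylhepta-2,6-dien-1-ol; 9 7-hydroxy-8-methoxy-2H-chromen-2-one (hydrangetin)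
Product: 10 7-{[(2E,5R)-5-(tert-butyldimethylsilyloxy)-3-methylhepta-2,6-dien-1-yl]oxy}-8-methoxy-2H-chromen-2-one
Conditions: PPh3, diisopropyl azodicarboxylate, THF, 0 °C → rt
Reagents that add atoms: none
Why: In this Mitsunobu etherification the acidic 7-hydroxyl of the coumarin (pKa near 8, conjugated with the lactone carbonyl) protonates the phosphine–azodicarboxylate betaine and its phenoxide displaces the primary allylic oxyphosphonium group at C1' by SN2, which keeps the E geometry and leaves the protected C5' centre alone.

Step 6
Reactants: 10 7-{[(2E,5R)-5-(tert-butyldimethylsilyloxy)-3-methylhepta-2,6-dien-1-yl]oxy}-8-methoxy-2H-chromen-2-one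
Product: 11 7-{[(2R,3R)-3-[(2R)-2-(tert-butyldimethylsilyloxy)but-3-en-1-yl]-3-methyloxiran-2-yl]methoxy}-8-methoxy-2H-chromen-2-one
Conditions: 1,2:4,5-di-O-isopropylidene-β-D-erythro-2,3-hexodiulo-2,6-pyranose (the D-fructose-derived ketone, 0.3 equiv), KHSO5 (as 2KHSO5·KHSO4·K2SO4), K2CO3, Bu4NHSO4 (cat.), MeCN–CH2(OMe)2 / aq. Na2B4O7–Na2EDTA buffer, pH about 10.5, −5 to 0 °C
Reagents that add atoms: potassium peroxymonosulfate (KHSO5), [K+].[O-]S(=O)(=O)OO
Why: KHSO5 adds to the carbonyl of the fructose-derived ketone and the adduct closes to a chiral dioxirane, which hands one oxygen atom to the C2'=C3' π bond in a concerted, asynchronous spiro transition state and regenerates the ketone (Shi asymmetric epoxidation, best known for E-trisubstituted alkenes, including those with an allylic ether oxygen and geranyl-type chains). The oxirane, the only ring formed, closes by this single [2+1] oxygen-atom transfer in which both C–O bonds arise on the same face, so the E geometry becomes the trans relation of C1' and C4'. C2' and C3' are set together by the catalyst: in the favoured spiro arrangement the small hydrogen at C2' takes the quadrant next to the dioxolane ring and the oxygen reaches the face that gives the (2'R,3'R) oxirane, the same sense as the (R,R) epoxides obtained from other E-trisubstituted alkenes with this ketone, while the C5' centre is too remote to interfere. Chemoselectivity among three C=C bonds is needed and comes from nucleophilicity: the trisubstituted alkene outpaces the monosubstituted vinyl group, which is also shielded by the neighbouring silyloxy group, and the pyranone C3=C4 bond, which is conjugated to the lactone carbonyl. The carbonate-buffered pH keeps the ketone from Baeyer–Villiger destruction, and the two-phase medium, low temperature and short contact time limit hydroxide attack on the lactone, which would reclose on neutralisation in any case.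

Step 7
Reactants: 11 7-{[(2R,3R)-3-[(2R)-2-(tert-butyldimethylsilyloxy)but-3-en-1-yl]-3-methyloxiran-2-yl]methoxy}-8-methoxy-2H-chromen-2-one
Product: 12 7-{[(2R,3R)-3-[(2R)-2-hydroxybut-3-en-1-yl]-3-methyloxiran-2-yl]methoxy}-8-methoxy-2H-chromen-2-one
Conditions: Bu4NF, AcOH (1:1), THF, 0 °C → rt
Reagents that add atoms: none
Why: Fluoride attacks silicon and releases the secondary alkoxide, which acetic acid protonates at once, so that neither the lactone nor the oxirane meets a strong base and the three stereocentres are untouched (standard silyl ether cleavage).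

Step 8
Reactants: 12 7-{[(2R,3R)-3-[(2R)-2-hydroxybut-3-en-1-yl]-3-methyloxiran-2-yl]methoxy}-8-methoxy-2H-chromen-2-one; 13 2-methylbut-2-ene (large excess)
Product: 14 7-{[(2R,3R)-3-[(2R)-2-hydroxy-4-methylpent-3-en-1-yl]-3-methyloxiran-2-yl]methoxy}-8-methoxy-2H-chromen-2-one (target)
Conditions: second-generation Grubbs catalyst RuCl2(=CHPh)(PCy3)(H2IMes) (5 mol %; H2IMes = 1,3-dimesitylimidazolidin-2-ylidene), 2-methylbut-2-ene/CH2Cl2, rt to 40 °C, sealed vessel
Reagents that add atoms: none
Why: In this ruthenium-carbene olefin cross-metathesis the terminal alkene of 12 exchanges its CH2 end for the isopropylidene unit of the excess 2-methylbut-2-ene with loss of propene, the trisubstituted product is inert to further metathesis, and the oxirane, the free hydroxyl and the conjugated endocyclic pyranone alkene are not engaged, so no stereocentre is created or touched.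

**Compound list**

1 | methyl 3-methylbut-2-enoate | COC(=O)C=C(C)C | starting material
2 | lithium 1-methoxy-3-methylbuta-1,3-dien-1-olate (lithium dienolate of 1) | [Li+].[O-]C(OC)=CC(C)=C | intermediate
3 | tert-butyl[(1-methoxy-3-methylbuta-1,3-dien-1-yl)oxy]dimethylsilane (silyl dienolate; ketene acetal geometry not controlled) | COC(O[Si](C)(C)C(C)(C)C)=CC(C)=C | intermediate
4 | acrolein (prop-2-enal) | C=CC=O | starting material
5 | methyl (2E,5R)-3-methyl-5-(trichlorosilyloxy)hepta-2,6-dienoate | COC(=O)/C=C(\C)C[C@@H](O[Si](Cl)(Cl)Cl)C=C | intermediate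
6 | methyl (2E,5R)-5-hydroxy-3-methylhepta-2,6-dienoate | COC(=O)/C=C(\C)C[C@@H](O)C=C | intermediate
7 | methyl (2E,5R)-5-(tert-butyldimethylsilyloxy)-3-methylhepta-2,6-dienoate | COC(=O)/C=C(\C)C[C@@H](O[Si](C)(C)C(C)(C)C)C=C | intermediate
8 | (2E,5R)-5-(tert-butyldimethylsilyloxy)-3-methylhepta-2,6-dien-1-ol | OC/C=C(\C)C[C@@H](O[Si](C)(C)C(C)(C)C)C=C | intermediate
9 | 7-hydroxy-8-methoxy-2H-chromen-2-one (hydrangetin) | COc1c(O)ccc2ccc(=O)oc12 | starting material
10 | 7-{[(2E,5R)-5-(tert-butyldimethylsilyloxy)-3-methylhepta-2,6-dien-1-yl]oxy}-8-methoxy-2H-chromen-2-one | COc1c(OC/C=C(\C)C[C@@H](O[Si](C)(C)C(C)(C)C)C=C)ccc2ccc(=O)oc12 | intermediate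
11 | 7-{[(2R,3R)-3-[(2R)-2-(tert-butyldimethylsilyloxy)but-3-en-1-yl]-3-methyloxiran-2-yl]methoxy}-8-methoxy-2H-chromen-2-one | COc1c(OC[C@H]2O[C@]2(C)C[C@@H](O[Si](C)(C)C(C)(C)C)C=C)ccc2ccc(=O)oc12 | intermediate
12 | 7-{[(2R,3R)-3-[(2R)-2-hydroxybut-3-en-1-yl]-3-methyloxiran-2-yl]methoxy}-8-methoxy-2H-chromen-2-one | COc1c(OC[C@H]2O[C@]2(C)C[C@@H](O)C=C)ccc2ccc(=O)oc12 | intermediate
13 | 2-methylbut-2-ene | CC=C(C)C | starting material
14 | 7-{[(2R,3R)-3-[(2R)-2-hydroxy-4-methylpent-3-en-1-yl]-3-methyloxiran-2-yl]methoxy}-8-methoxy-2H-chromen-2-one | COc1c(OC[C@H]2O[C@]2(C)C[C@@H](O)C=C(C)C)ccc2ccc(=O)oc12 | target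

**Step count**

Total: 8 steps. Longest linear sequence: 8 steps (1 → 14).

**Steps most likely to fail**

Step 6. What may go wrong: slow oxygen transfer to an alkene that the allylic aryloxy group makes electron-poorer, so that the ketone catalyst is lost to Baeyer–Villiger oxidation first, enantiofacial selectivity erodes and the lactone is opened by the basic buffer over the long reaction time. Fallback (hydroxyl-directed epoxidation before the ether is formed): setting out from allylic alcohol 8, Katsuki–Sharpless epoxidation with Ti(OiPr)4, D-(−)-diethyl tartrate and t-BuOOH (4 Å molecular sieves, CH2Cl2, −20 °C) should give [(2R,3R)-3-[(2R)-2-(tert-butyldimethylsilyloxy)but-3-en-1-yl]-3-methyloxiran-2-yl]methanol F1. The D-tartrate is chosen because the L-ester gives the (2S,3S) oxirane from E allylic alcohols of this substitution pattern. The vinyl group, part of an allylic silyl ether, is not a substrate for the titanium alkoxide catalyst. Mitsunobu coupling of F1 with phenol 9 (PPh3, diisopropyl azodicarboxylate, THF), which leaves 2,3-epoxy alcohols intact, then comes back to the route at 11.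

Step 2. What may go wrong: low enantiofacial discrimination with the smallest enal, or competing conjugate addition and oligomerisation of acrolein. Fallback (resolution in place of catalyst control): from 3 and 4, the same addition promoted by an achiral Lewis acid (BF3·OEt2, CH2Cl2, −78 °C) should give racemic methyl (2E)-5-hydroxy-3-methylhepta-2,6-dienoate F2. Acylation with vinyl acetate and immobilised lipase B from Candida antarctica (t-BuOMe, rt), taken just past half conversion, is expected to esterify the S enantiomer (vinyl as the medium and the chain as the large substituent) to methyl (2E,5S)-5-acetoxy-3-methylhepta-2,6-dienoate F3. The R alcohol is left, is separated by chromatography and is 6, where the route is rejoined.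

Step 8. What may go wrong: incomplete metathesis that cannot be forced on the last intermediate, or degradation of the tertiary epoxy alcohol by ruthenium species (hydride-induced isomerisation of the allylic alcohol, Lewis-acid opening of the oxirane). Fallback (metathesis moved to the simplest intermediate, and the oxirane made by a hydroxyl-directed epoxidation that tolerates a second trisubstituted alkene): from hydroxy ester 6, cross-metathesis with 13 under the same catalyst should give methyl (2E,5R)-5-hydroxy-3,7-dimethylocta-2,6-dienoate F4. Silylation (TBSCl, imidazole, DMF) gives methyl (2E,5R)-5-(tert-butyldimethylsilyloxy)-3,7-dimethylocta-2,6-dienoate F5, and i-Bu2AlH reduction gives (2E,5R)-5-(tert-butyldimethylsilyloxy)-3,7-dimethylocta-2,6-dien-1-ol F6. Katsuki–Sharpless epoxidation [Ti(OiPr)4, D-(−)-diethyl tartrate, t-BuOOH], which only touches the alkene of the allylic alcohol, should give [(2R,3R)-3-[(2R)-2-(tert-butyldimethylsilyloxy)-4-methylpent-3-en-1-yl]-3-methyloxiran-2-yl]methanol F7. Mitsunobu coupling with 9 gives 7-{[(2R,3R)-3-[(2R)-2-(tert-butyldimethylsilyloxy)-4-methylpent-3-en-1-yl]-3-methyloxiran-2-yl]methoxy}-8-methoxy-2H-chromen-2-one F8, and Bu4NF/AcOH comes back to the route at the target 14.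

**Further compounds**

F1 | step 6 | [(2R,3R)-3-[(2R)-2-(tert-butyldimethylsilyloxy)but-3-en-1-yl]-3-methyloxiran-2-yl]methanol | OC[C@H]1O[C@]1(C)C[C@@H](O[Si](C)(C)C(C)(C)C)C=C
F2 | step 2 | racemic methyl (2E)-5-hydroxy-3-methylhepta-2,6-dienoate | COC(=O)/C=C(\C)CC(O)C=C
F3 | step 2 | methyl (2E,5S)-5-acetoxy-3-methylhepta-2,6-dienoate | COC(=O)/C=C(\C)C[C@H](OC(C)=O)C=C
F4 | step 8 | methyl (2E,5R)-5-hydroxy-3,7-dimethylocta-2,6-dienoate | COC(=O)/C=C(\C)C[C@@H](O)C=C(C)C
F5 | step 8 | methyl (2E,5R)-5-(tert-butyldimethylsilyloxy)-3,7-dimethylocta-2,6-dienoate | COC(=O)/C=C(\C)C[C@@H](O[Si](C)(C)C(C)(C)C)C=C(C)C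
F6 | step 8 | (2E,5R)-5-(tert-butyldimethylsilyloxy)-3,7-dimethylocta-2,6-dien-1-ol | OC/C=C(\C)C[C@@H](O[Si](C)(C)C(C)(C)C)C=C(C)C
F7 | step 8 | [(2R,3R)-3-[(2R)-2-(tert-butyldimethylsilyloxy)-4-methylpent-3-en-1-yl]-3-methyloxiran-2-yl]methanol | OC[C@H]1O[C@]1(C)C[C@@H](O[Si](C)(C)C(C)(C)C)C=C(C)C
F8 | step 8 | 7-{[(2R,3R)-3-[(2R)-2-(tert-butyldimethylsilyloxy)-4-methylpent-3-en-1-yl]-3-methyloxiran-2-yl]methoxy}-8-methoxy-2H-chromen-2-one | COc1c(OC[C@H]2O[C@]2(C)C[C@@H](O[Si](C)(C)C(C)(C)C)C=C(C)C)ccc2ccc(=O)oc12
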